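## Retrosynthetic overview

1. The C24 chain, its (Z)-alkene and ring carbon C2 all come from methyl nervonate (1), whose ester carbon is taken through aluminium hemiacetal (2) to the aldehyde carbon of (3).
2. Ring carbons C3–C6 and the methyl group come from phosphonate (4) and amide (5), joined through dianion (6) and adduct (7) by an acyl C–C disconnection to the C5 reagent (8).
3. The C2–C3 bond is disconnected as a C=C bond (Horner–Wadsworth–Emmons): dianion (9) of 8 plus 3 gives the acyclic dienedione (10).
4. Key disconnection: the O1–C2 bond of the target (11), which the SMILES defines as the (2R) enantiomer. An enantioselective 6-endo-trig oxa-Michael closure of 10 forms the only ring last and sets the only stereocentre in the same C–O bond-forming event.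

Assumption: methyl nervonate (1) is taken as purchasable in gram quantities.

## Route

Step 1
Reactants: 1 methyl (15Z)-tetracos-15-enoate (methyl nervonate)
Product: 3 (15Z)-tetracos-15-enal, via aluminium hemiacetal 2 (not isolated)
Conditions: i-Bu2AlH (1.1 equiv), CH2Cl2, −78 °C, 1 h; MeOH, then aq. potassium sodium tartrate, rt
Reagents that add atoms: none
Why: Partial reduction of an ester with i-Bu2AlH: at −78 °C the tetrahedral aluminium hemiacetal 2 does not collapse, so no second hydride is delivered and the aldehyde is released only on hydrolysis, while the isolated (Z)-alkene is inert to hydroalumination at this temperature.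

Step 2
Reactants: 4 diethyl (2-oxopropyl)phosphonate; 5 N-methoxy-N-methylacetamide
Product: 8 diethyl (2,4-dioxopentyl)phosphonate, via dilithium dianion 6 (not isolated), via tetrahedral adduct 7 (not isolated)
Conditions: LiN(i-Pr)2 (2.1 equiv), THF, −78 → 0 °C; 5 (1.0 equiv), −78 → 0 °C; cold 1 M HCl
Reagents that add atoms: none
Why: Claisen-type acylation of a 1,3-dianion: the last-formed terminal carbanion of 6 is the more nucleophilic site and attacks the Weinreb amide, whose chelated tetrahedral adduct 7 neither over-adds nor releases the acidic β-diketone until the acid quench.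

Step 3
Reactants: 3 (15Z)-tetracos-15-enal; 8 diethyl (2,4-dioxopentyl)phosphonate
Product: 10 (5E,20Z)-nonacosa-5,20-diene-2,4-dione, via disodium dianion 9 (not isolated)
Conditions: 8 (1.2 equiv), NaH (2.5 equiv), THF, 0 °C → rt; 3, 0 °C → rt, 4 h; cold 0.5 M HCl to pH 3–4
Reagents that add atoms: none
Why: Horner–Wadsworth–Emmons olefination: dianion 9 reacts through its phosphonate carbanion, the stabilised β-ketophosphonate gives the (E)-enone, and the product stays in the pot as its chelated sodium diketonate, which cannot cyclise, until the cold acid quench; the remote (Z)-alkene is untouched.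

Step 4
Reactants: 10 (5E,20Z)-nonacosa-5,20-diene-2,4-dione
Product: 11 (2R)-6-methyl-2-[(14Z)-tricos-14-en-1-yl]-2,3-dihydro-4H-pyran-4-one (target)
Conditions: quinine-derived squaramide 3-{[3,5-bis(trifluoromethyl)phenyl]amino}-4-{[(8α,9S)-6′-methoxycinchonan-9-yl]amino}cyclobut-3-ene-1,2-dione (10 mol %), PhMe (0.02 M), −20 °C, 48–72 h; short silica plug
Reagents that add atoms: none
Why: Proposed new method: a catalytic enantioselective 6-endo-trig oxa-Michael cyclisation of an acyclic alkenyl β-diketone is proposed here as new; the quinuclidine nitrogen deprotonates the acidic enol O–H (pKa about 9 in water) to give a chiral ammonium dienolate, the squaramide N–H pair binds the C4 oxygen and so holds the diketonate in the non-chelated s-trans conformer in which the oxygen on C2 can reach C6, the catalyst pocket selects one helical twist about the C4–C5 bond so that this oxygen adds to the Re face of C6 of the (E)-enone (Re-face C–O bond formation gives the 2R centre), and the ammonium ion then protonates C5 of the cross-conjugated enolate to release the vinylogous ester; ring closure should be downhill for an alkyl-substituted enone, and the reverse E1cB ring opening would require the weak amine to remove a C3–H of pKa above 20, so the product should hold its configuration at −20 °C, while high dilution suppresses intermolecular C-Michael addition; closest known reaction types are the cinchona- and amine–thiourea-catalysed asymmetric oxa-Michael cyclisation of 2′-hydroxychalcone-type substrates to flavanones (same O–C=C–C(=O)–C=C topology), the activation of acetylacetone-type pronucleophiles by the same squaramides, and the racemic acid- or base-mediated cyclisation of alkenyl β-diketones to 2,3-dihydro-4H-pyran-4-ones.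

## Compound list

1 | methyl (15Z)-tetracos-15-enoate (methyl nervonate) | CCCCCCCC/C=C\CCCCCCCCCCCCCC(=O)OC | starting material
2 | diisobutylaluminium hemiacetal of 1: [(15Z)-1-methoxytetracos-15-en-1-yl]oxy-diisobutylalane | CCCCCCCC/C=C\CCCCCCCCCCCCCC(OC)O[Al](CC(C)C)CC(C)C | intermediate
3 | (15Z)-tetracos-15-enal | CCCCCCCC/C=C\CCCCCCCCCCCCCC=O | intermediate
4 | diethyl (2-oxopropyl)phosphonate | CCOP(=O)(OCC)CC(C)=O | starting material
5 | N-methoxy-N-methylacetamide | CC(=O)N(C)OC | starting material
6 | dilithium 1,3-dianion of 4 (carbanions at C1 and C3 of the oxopropyl group) | [Li+].[Li+].CCOP(=O)(OCC)[CH-]C(=O)[CH2-] | intermediate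
7 | dilithium tetrahedral adduct of 6 with 5 (alkoxide at the former amide carbon, carbanion α to phosphorus) | [Li+].[Li+].CCOP(=O)(OCC)[CH-]C(=O)CC(C)([O-])N(C)OC | intermediate
8 | diethyl (2,4-dioxopentyl)phosphonate | CCOP(=O)(OCC)CC(=O)CC(C)=O | intermediate
9 | disodium 1,3-dianion of 8 (carbanions at C1 and C3 of the dioxopentyl group) | [Na+].[Na+].CCOP(=O)(OCC)[CH-]C(=O)[CH-]C(C)=O | intermediate
10 | (5E,20Z)-nonacosa-5,20-diene-2,4-dione (drawn as the diketo tautomer; exists largely as the chelated enol) | CCCCCCCC/C=C\CCCCCCCCCCCCC/C=C/C(=O)CC(C)=O | intermediate
11 | (2R)-6-methyl-2-[(14Z)-tricos-14-en-1-yl]-2,3-dihydro-4H-pyran-4-one | CCCCCCCC/C=C\CCCCCCCCCCCCC[C@@H]1CC(=O)C=C(C)O1 | target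

## Step count and risks

Total step count: 4. Longest linear sequence: 3 steps (1 → 3 → 10 → 11); step 2 is a one-step side branch.

**Most likely to fail: step 4 (the proposed new cyclisation).** The dienolate is a weak Michael donor and acceptor, so the reaction may be slow. Reversible ring opening could erode the enantiomeric excess. The absolute sense of induction is a prediction, not an established result; the quinidine-derived pseudoenantiomeric squaramide is the mirror-image option if the quinine-derived catalyst gives the antipode. Compound 10 should be purified quickly on neutral silica and stored cold so that no racemic background closure precedes the step.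

The fallback uses known chemistry, sets out from aldehyde 3 and comes back to the route at 11. Acetylacetone is doubly silylated (Me3SiOTf, Et3N, Et2O, 0 °C) to 2,4-bis(trimethylsilyloxy)penta-1,3-diene F1. A catalytic enantioselective vinylogous Mukaiyama aldol addition of F1 to 3 (Ti(OiPr)4/(S)-BINOL, 10–20 mol %, THF, −78 → −20 °C), followed by mild acid desilylation, gives (6R,20Z)-6-hydroxynonacos-20-ene-2,4-dione F2. (S)-BINOL is the antipode expected, by analogy with titanium–BINOL additions to unbranched aliphatic aldehydes, to direct the diene to the Si face and give the (6R) carbinol; this is confirmed by Mosher ester analysis of F2. Treatment of F2 with CF3CO2H in CH2Cl2 at rt then closes the ring by hemiketalisation at the acetyl carbonyl and dehydration. This C–O bond formation does not touch the carbinol centre and gives 11.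

**Second: step 3 (olefination with a dianion and an enolisable aldehyde).** Aldol self-condensation of 3 or incomplete dianion formation could lower the yield. The fallback sets out from 3 and comes back at 10. Wittig olefination of 3 with Ph3P=CHC(O)CH3 (PhMe, 80 °C) gives (3E,18Z)-heptacosa-3,18-dien-2-one F3. Direct C-acetylation of its methyl ketone under soft enolisation (MgBr2·OEt2, i-Pr2NEt, 1-acetylbenzotriazole, CH2Cl2, rt) then gives 10 without needing phosphonate 8.

**Third: step 2 (acylation of the dianion).** Proton transfer from the acetyl group of 5 can quench dianion 6 and return 4. The fallback sets out from 4 and comes back at 8. Dianion 6, made as in step 2, is added to acetaldehyde at −78 °C; carbonyl addition outruns proton transfer and gives diethyl (4-hydroxy-2-oxopentyl)phosphonate F4. Oxidation of the β-hydroxy ketone (Dess–Martin periodinane, 1.1 equiv, CH2Cl2, 0 °C) then gives 8.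

## Further compounds

F1 | step 4 | 2,4-bis(trimethylsilyloxy)penta-1,3-diene | C=C(O[Si](C)(C)C)C=C(C)O[Si](C)(C)C
F2 | step 4 | (6R,20Z)-6-hydroxynonacos-20-ene-2,4-dione | CCCCCCCC/C=C\CCCCCCCCCCCCC[C@@H](O)CC(=O)CC(C)=O
F3 | step 3 | (3E,18Z)-heptacosa-3,18-dien-2-one | CCCCCCCC/C=C\CCCCCCCCCCCCC/C=C/C(C)=O
F4 | step 2 | diethyl (4-hydroxy-2-oxopentyl)phosphonate | CCOP(=O)(OCC)CC(=O)CC(C)O
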